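**Strategy.** The route rests on disconnecting both bonds to C2 of the dihydrofuran ring, C2–C3 and O1–C2. C3, a diarylmethine ortho to the ring-B phenol oxygen, is the exocyclic carbon of an o-quinone methide. C2, which carries only the 4-hydroxyphenyl group, is a benzylidene carbon delivered by a chiral benzylsulfonium ylide. One base-mediated [4+1] annulation of racemic sulfone 7 with thiolanium salt 14 should therefore build the ring, both stereocentres and the trans relationship, leaving an aryl bromide at C5. That bromide becomes a boronic acid, which a rhodium-catalysed asymmetric conjugate addition joins to the 8-substituted chromone 24. One acidic step then removes all protecting groups.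

Key step: step 10

Assumption: 5,7-dihydroxychromone is taken as purchasable, and the sense of induction of the (2R,5R)-thiolane (step 10) and of the (S,S)-diene (step 17) is assigned by analogy with sulfur-ylide epoxidation and arylation of cyclic enones; both antipodes of each are available, so a model run can correct the choice without changing the route.

**Step 1**
Reactants: 1 5-bromo-2,4-dihydroxybenzaldehyde
Product: 2 5-bromo-2-hydroxy-4-(methoxymethoxy)benzaldehyde
Conditions: MOMCl (1.05 equiv), K2CO3, acetone, 0 °C → rt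
Reagents that add atoms: chloromethyl methyl ether, COCCl
Why: Williamson-type O-alkylation should occur only at the 4-hydroxyl, because the 2-hydroxyl is held in a hydrogen bond to the aldehyde and is the less acidic of the two.

**Step 2**
Reactants: 3 5-bromoresorcinol
Product: 4 1-bromo-3,5-bis(methoxymethoxy)benzene
Conditions: MOMCl (2.5 equiv), i-Pr2NEt, CH2Cl2, 0 °C → rt
Reagents that add atoms: chloromethyl methyl ether, COCCl
Why: Exhaustive Williamson-type O-alkylation of both phenols with a hindered amine base is routine and leaves the aryl bromide untouched.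

**Step 3**
Reactants: 4 1-bromo-3,5-bis(methoxymethoxy)benzene; 2 5-bromo-2-hydroxy-4-(methoxymethoxy)benzaldehyde
Product: 6 rac-[5-bromo-2-hydroxy-4-(methoxymethoxy)phenyl][3,5-bis(methoxymethoxy)phenyl]methanol, via 3,5-bis(methoxymethoxy)phenylmagnesium bromide 5 (not isolated)
Conditions: 4 (2.3 equiv), Mg, I2 (cat.), THF, 50 °C; then 2, 0 °C → rt; aq. NH4Cl
Reagents that add atoms: none
Why: Grignard formation and 1,2-addition to the aldehyde, in which one equivalent of 5 is spent on the free phenol and the second adds to the carbonyl, while the aryl bromide of 2 and the MOM ethers are inert at this temperature; the racemic carbinol centre is erased in step 10.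

**Step 4**
Reactants: 6 rac-[5-bromo-2-hydroxy-4-(methoxymethoxy)phenyl][3,5-bis(methoxymethoxy)phenyl]methanol
Product: 7 rac-2-{[3,5-bis(methoxymethoxy)phenyl](4-methylbenzenesulfonyl)methyl}-4-bromo-5-(methoxymethoxy)phenol
Conditions: p-TolSO2H (1.5 equiv), CH2Cl2, 0 °C → rt
Reagents that add atoms: p-toluenesulfinic acid, Cc1ccc(cc1)S(=O)O
Why: SN1 substitution, since the ortho-hydroxy, para-alkoxy benzhydrol ionises under the weak acidity of the sulfinic acid and is trapped at sulfur to give the sulfone, while this acid should be too weak to cleave aryl MOM ethers in an aprotic solvent.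

**Step 5**
Reactants: 8 4-hydroxybenzyl alcohol
Product: 9 [4-(methoxymethoxy)phenyl]methanol
Conditions: MOMCl (1.05 equiv), K2CO3, acetone, 0 °C → rt
Reagents that add atoms: chloromethyl methyl ether, COCCl
Why: Chemoselective Williamson O-alkylation, because carbonate deprotonates only the phenol and not the benzylic alcohol.

**Step 6**
Reactants: 9 [4-(methoxymethoxy)phenyl]methanol
Product: 10 1-(bromomethyl)-4-(methoxymethoxy)benzene
Conditions: CBr4, PPh3, CH2Cl2, 0 °C; used at once
Reagents that add atoms: carbon tetrabromide, BrC(Br)(Br)Br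
Why: The Appel reaction converts the primary benzylic alcohol into the bromide under neutral conditions that spare the MOM acetal.

**Step 7**
Reactants: 11 (2S,5S)-hexane-2,5-diol
Product: 12 (2S,5S)-hexane-2,5-diyl dimethanesulfonate
Conditions: MsCl, Et3N, CH2Cl2, –20 → 0 °C
Reagents that add atoms: methanesulfonyl chloride, CS(=O)(=O)Cl
Why: O-Sulfonylation takes place at oxygen only, so both stereocentres are retained.

**Step 8**
Reactants: 12 (2S,5S)-hexane-2,5-diyl dimethanesulfonate
Product: 13 (2R,5R)-2,5-dimethylthiolane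
Conditions: Na2S·9H2O, EtOH, rt → 40 °C
Reagents that add atoms: sodium sulfide, [Na+].[Na+].[S-2]
Why: Double SN2 displacement by sulfide (intermolecular, then 5-exo-tet) inverts both centres, turning the (2S,5S)-dimesylate into the (2R,5R)-thiolane.

**Step 9**
Reactants: 13 (2R,5R)-2,5-dimethylthiolane; 10 1-(bromomethyl)-4-(methoxymethoxy)benzene
Product: 14 (2R,5R)-1-[4-(methoxymethoxy)benzyl]-2,5-dimethylthiolan-1-ium tetrafluoroborate
Conditions: AgBF4, CH2Cl2, –30 °C → rt, dark
Reagents that add atoms: silver tetrafluoroborate, [Ag+].F[B-](F)(F)F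
Why: S-Alkylation of the thioether by the activated benzylic bromide is made irreversible by precipitation of AgBr, the non-nucleophilic counter-ion keeps the electron-rich benzylsulfonium from reverting, and the C2 axis of the thiolane makes both sulfur lone pairs equivalent so that one salt forms.

**Step 10**
Reactants: 7 rac-2-{[3,5-bis(methoxymethoxy)phenyl](4-methylbenzenesulfonyl)methyl}-4-bromo-5-(methoxymethoxy)phenol; 14 (2R,5R)-1-[4-(methoxymethoxy)benzyl]-2,5-dimethylthiolan-1-ium tetrafluoroborate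
Product: 18 (2R,3R)-5-bromo-3-[3,5-bis(methoxymethoxy)phenyl]-6-(methoxymethoxy)-2-[4-(methoxymethoxy)phenyl]-2,3-dihydro-1-benzofuran, via o-quinone methide 15 (not isolated), via sulfonium benzylide 16 (not isolated), via phenoxide–sulfonium betaine 17 (not isolated)
Conditions: 14 (1.3 equiv), Cs2CO3 (3.5 equiv), CH2Cl2–MeCN, –20 °C → rt
Reagents that add atoms: none
Why: Proposed new method: Cs2CO3 should deprotonate the phenol of 7 and expel sulfinate (E1cB) to give o-quinone methide 15, and deprotonate salt 14 to benzylide 16, whose carbon adds to the exocyclic methide carbon (C3 of the product) with rearomatisation to betaine 17, after which the phenoxide oxygen displaces the neutral thiolane from the former ylide carbon (C2); the closest known reaction types are the [4+1] annulation of sulfone-derived o-quinone methides with carbonyl-stabilised sulfonium ylides and the asymmetric Corey–Chaykovsky epoxidation with benzylides of C2-symmetric thiolanes, the extension being an aryl-stabilised ylide carried by a chiral sulfide. The single ring closes in the 5-exo-tet mode, by SN2 attack of O1 on C2 with inversion. C2 is controlled by the thiolane, whose two methyl groups fix the ylide conformation and expose one face of the ylide carbon, so that after the invertive closure C2 should be R. C3 is set in the same C–C bond formation, where the two aryl groups avoid each other to give the anti betaine (a syn betaine can still epimerise at the acidic carbon next to sulfonium), and the invertive closure turns this into the trans ring, hence 3R. The step needs C-alkylation of the methide by the ylide to outrun benzyl transfer from the electron-rich sulfonium to phenoxide or sulfinate, which the non-nucleophilic BF4 counter-ion, the gradual release of 15 by the heterogeneous base and the electrophilicity of the methide (kept persistent by the para MOM-oxy group) should secure; the aryl bromide and MOM ethers are inert to carbonate.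

**Step 11**
Reactants: 19 5,7-dihydroxy-4H-chromen-4-one
Product: 20 5,7-bis(methoxymethoxy)-4H-chromen-4-one
Conditions: NaH (2.4 equiv), MOMCl (2.6 equiv), DMF, 0 °C → rt
Reagents that add atoms: chloromethyl methyl ether, COCCl
Why: Williamson double O-alkylation, with NaH needed to break the hydrogen bond of the chelated 5-hydroxyl.

**Step 12**
Reactants: 20 5,7-bis(methoxymethoxy)-4H-chromen-4-one
Product: 21 8-iodo-5,7-bis(methoxymethoxy)-4H-chromen-4-one
Conditions: BnMe3N·ICl2 (1.1 equiv), CaCO3, CH2Cl2–MeOH, rt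
Reagents that add atoms: benzyltrimethylammonium dichloroiodate, C[N+](C)(C)Cc1ccccc1.Cl[I-]Cl
Why: Electrophilic aromatic iodination of the phloroglucinol-type ring A should go to C8, which is para to the 5-alkoxy group and less hindered than C6 lying between two MOM ethers, the regiochemistry established for 5,7-dialkoxy chromones and flavones.

**Step 13**
Reactants: 21 8-iodo-5,7-bis(methoxymethoxy)-4H-chromen-4-one
Product: 22 5,7-bis(methoxymethoxy)-8-(3-methylbut-2-en-1-yl)-4H-chromen-4-one
Conditions: tributyl(3-methylbut-2-en-1-yl)stannane (1.3 equiv), Pd(PPh3)4 (5 mol %), DMF, 90 °C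
Reagents that add atoms: tributyl(3-methylbut-2-en-1-yl)stannane, CCCC[Sn](CCCC)(CCCC)CC=C(C)C
Why: Stille coupling transfers the prenyl group to the aryl iodide through its primary carbon under neutral conditions that leave the chromone carbonyl and MOM ethers alone.

**Step 14**
Reactants: 22 5,7-bis(methoxymethoxy)-8-(3-methylbut-2-en-1-yl)-4H-chromen-4-one
Product: 23 8-[(2E)-4-hydroxy-3-methylbut-2-en-1-yl]-5,7-bis(methoxymethoxy)-4H-chromen-4-one
Conditions: SeO2 (0.3 equiv), t-BuOOH (2 equiv), CH2Cl2, 0 °C → rt; stopped before full conversion, 22 recycled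
Reagents that add atoms: tert-butyl hydroperoxide, CC(C)(C)OO; selenium dioxide (oxygen carrier), O=[Se]=O
Why: Riley allylic oxidation (ene reaction, then [2,3]-sigmatropic shift) attacks the methyl group trans to the chain at the more substituted alkene terminus, which should give the (E)-allylic alcohol, and partial conversion limits over-oxidation to the enal.

**Step 15**
Reactants: 23 8-[(2E)-4-hydroxy-3-methylbut-2-en-1-yl]-5,7-bis(methoxymethoxy)-4H-chromen-4-one
Product: 24 8-[(2E)-4-{[tert-butyl(dimethyl)silyl]oxy}-3-methylbut-2-en-1-yl]-5,7-bis(methoxymethoxy)-4H-chromen-4-one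
Conditions: TBSCl, imidazole, CH2Cl2, rt
Reagents that add atoms: tert-butyldimethylsilyl chloride, CC(C)(C)[Si](C)(C)Cl
Why: Imidazole-promoted O-silylation masks the primary allylic alcohol against rhodium alkoxide chemistry in step 17, and the ether is removed again in the final acidic step.

**Step 16**
Reactants: 18 (2R,3R)-5-bromo-3-[3,5-bis(methoxymethoxy)phenyl]-6-(methoxymethoxy)-2-[4-(methoxymethoxy)phenyl]-2,3-dihydro-1-benzofuran
Product: 27 [(2R,3R)-3-[3,5-bis(methoxymethoxy)phenyl]-6-(methoxymethoxy)-2-[4-(methoxymethoxy)phenyl]-2,3-dihydro-1-benzofuran-5-yl]boronic acid, via aryllithium 25 (not isolated), via lithium aryltriisopropoxyborate 26 (not isolated)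
Conditions: B(OiPr)3 (2 equiv), THF, –78 °C; n-BuLi (1.1 equiv); → 0 °C; aq. NH4Cl; used crude
Reagents that add atoms: triisopropyl borate, CC(C)OB(OC(C)C)OC(C)C; water, O
Why: Bromine–lithium exchange at –78 °C should outrun MOM-directed ortho-lithiation and benzylic deprotonation, and the aryllithium is captured at once by the borate already in the flask (in situ quench borylation), so both ring stereocentres stay untouched.

**Step 17**
Reactants: 27 [(2R,3R)-3-[3,5-bis(methoxymethoxy)phenyl]-6-(methoxymethoxy)-2-[4-(methoxymethoxy)phenyl]-2,3-dihydro-1-benzofuran-5-yl]boronic acid; 24 8-[(2E)-4-{[tert-butyl(dimethyl)silyl]oxy}-3-methylbut-2-en-1-yl]-5,7-bis(methoxymethoxy)-4H-chromen-4-one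
Product: 28 (2S)-2-[(2R,3R)-3-[3,5-bis(methoxymethoxy)phenyl]-6-(methoxymethoxy)-2-[4-(methoxymethoxy)phenyl]-2,3-dihydro-1-benzofuran-5-yl]-8-[(2E)-4-{[tert-butyl(dimethyl)silyl]oxy}-3-methylbut-2-en-1-yl]-5,7-bis(methoxymethoxy)-2,3-dihydro-4H-chromen-4-one
Conditions: 27 (1.0 equiv), 24 (1.2 equiv), [RhCl(C2H4)2]2 (2.5 mol %), (1S,4S)-2,5-diphenylbicyclo[2.2.2]octa-2,5-diene (5.5 mol %), KOH (0.2 equiv), dioxane–H2O (10:1), 30 °C
Reagents that add atoms: none
Why: Rhodium-catalysed asymmetric 1,4-addition of an arylboronic acid to a chromone (Hayashi–Miyaura reaction), in which the aryl–rhodium species inserts the C2=C3 bond on the Re face of C2 under control of the chiral diene (setting 2S, the dihydrofuran stereocentres being remote) and water protonates the resulting rhodium enolate.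

**Step 18**
Reactants: 28 the protected flavanone of step 17
Product: 29 (2S)-2-[(2R,3R)-3-(3,5-dihydroxyphenyl)-6-hydroxy-2-(4-hydroxyphenyl)-2,3-dihydro-1-benzofuran-5-yl]-5,7-dihydroxy-8-[(2E)-4-hydroxy-3-methylbut-2-en-1-yl]-2,3-dihydro-4H-chromen-4-one
Conditions: HCl (3 M aq.)–MeOH–THF, rt
Reagents that add atoms: none
Why: Acid-catalysed transacetalisation of the seven aryl MOM ethers and methanolysis of the primary silyl ether should proceed at room temperature, where the flavanone C2, the trans-dihydrofuran and the poorly ionisable 2-methylallyl-type alcohol are expected to survive.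

**Compound list**

1 | 5-bromo-2,4-dihydroxybenzaldehyde | O=Cc1cc(Br)c(O)cc1O | starting material
2 | 5-bromo-2-hydroxy-4-(methoxymethoxy)benzaldehyde | O=Cc1cc(Br)c(OCOC)cc1O | intermediate
3 | 5-bromoresorcinol | Oc1cc(O)cc(Br)c1 | starting material
4 | 1-bromo-3,5-bis(methoxymethoxy)benzene | COCOc1cc(Br)cc(OCOC)c1 | intermediate
5 | 3,5-bis(methoxymethoxy)phenylmagnesium bromide | COCOc1cc(cc(OCOC)c1)[Mg]Br | intermediate
6 | rac-[5-bromo-2-hydroxy-4-(methoxymethoxy)phenyl][3,5-bis(methoxymethoxy)phenyl]methanol | OC(c1cc(OCOC)cc(OCOC)c1)c1cc(Br)c(OCOC)cc1O | intermediate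
7 | rac-2-{[3,5-bis(methoxymethoxy)phenyl](4-methylbenzenesulfonyl)methyl}-4-bromo-5-(methoxymethoxy)phenol | Cc1ccc(cc1)S(=O)(=O)C(c1cc(OCOC)cc(OCOC)c1)c1cc(Br)c(OCOC)cc1O | intermediate
8 | 4-hydroxybenzyl alcohol | OCc1ccc(O)cc1 | starting material
9 | [4-(methoxymethoxy)phenyl]methanol | OCc1ccc(OCOC)cc1 | intermediate
10 | 1-(bromomethyl)-4-(methoxymethoxy)benzene | BrCc1ccc(OCOC)cc1 | intermediate
11 | (2S,5S)-hexane-2,5-diol | C[C@H](O)CC[C@H](C)O | starting material
12 | (2S,5S)-hexane-2,5-diyl dimethanesulfonate | C[C@H](OS(C)(=O)=O)CC[C@H](C)OS(C)(=O)=O | intermediate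
13 | (2R,5R)-2,5-dimethylthiolane | C[C@@H]1CC[C@@H](C)S1 | intermediate
14 | (2R,5R)-1-[4-(methoxymethoxy)benzyl]-2,5-dimethylthiolan-1-ium tetrafluoroborate | C[C@@H]1CC[C@@H](C)[S+]1Cc1ccc(OCOC)cc1.F[B-](F)(F)F | intermediate
15 | 6-{[3,5-bis(methoxymethoxy)phenyl]methylidene}-4-bromo-3-(methoxymethoxy)cyclohexa-2,4-dien-1-one (o-quinone methide) | O=C1C=C(OCOC)C(Br)=CC1=Cc1cc(OCOC)cc(OCOC)c1 | intermediate
16 | (2R,5R)-2,5-dimethylthiolan-1-ium [4-(methoxymethoxy)phenyl]methylide (sulfonium benzylide) | C[C@@H]1CC[C@@H](C)[S+]1[CH-]c1ccc(OCOC)cc1 | intermediate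
17 | 4-bromo-2-{(1R,2S)-1-[3,5-bis(methoxymethoxy)phenyl]-2-[(2R,5R)-2,5-dimethylthiolan-1-ium-1-yl]-2-[4-(methoxymethoxy)phenyl]ethyl}-5-(methoxymethoxy)phenolate (betaine) | [O-]c1cc(OCOC)c(Br)cc1[C@@H](c1cc(OCOC)cc(OCOC)c1)[C@@H](c1ccc(OCOC)cc1)[S+]1[C@H](C)CC[C@H]1C | intermediate
18 | (2R,3R)-5-bromo-3-[3,5-bis(methoxymethoxy)phenyl]-6-(methoxymethoxy)-2-[4-(methoxymethoxy)phenyl]-2,3-dihydro-1-benzofuran | Brc1cc3c(cc1OCOC)O[C@@H](c1ccc(OCOC)cc1)[C@@H]3c1cc(OCOC)cc(OCOC)c1 | intermediate
19 | 5,7-dihydroxy-4H-chromen-4-one | O=c1ccoc2cc(O)cc(O)c12 | starting material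
20 | 5,7-bis(methoxymethoxy)-4H-chromen-4-one | O=c1ccoc2cc(OCOC)cc(OCOC)c12 | intermediate
21 | 8-iodo-5,7-bis(methoxymethoxy)-4H-chromen-4-one | O=c1ccoc2c(I)c(OCOC)cc(OCOC)c12 | intermediate
22 | 5,7-bis(methoxymethoxy)-8-(3-methylbut-2-en-1-yl)-4H-chromen-4-one | O=c1ccoc2c(CC=C(C)C)c(OCOC)cc(OCOC)c12 | intermediate
23 | 8-[(2E)-4-hydroxy-3-methylbut-2-en-1-yl]-5,7-bis(methoxymethoxy)-4H-chromen-4-one | O=c1ccoc2c(C/C=C(\C)CO)c(OCOC)cc(OCOC)c12 | intermediate
24 | 8-[(2E)-4-{[tert-butyl(dimethyl)silyl]oxy}-3-methylbut-2-en-1-yl]-5,7-bis(methoxymethoxy)-4H-chromen-4-one | O=c1ccoc2c(C/C=C(\C)CO[Si](C)(C)C(C)(C)C)c(OCOC)cc(OCOC)c12 | intermediate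
25 | [(2R,3R)-3-[3,5-bis(methoxymethoxy)phenyl]-6-(methoxymethoxy)-2-[4-(methoxymethoxy)phenyl]-2,3-dihydro-1-benzofuran-5-yl]lithium | [Li]c1cc3c(cc1OCOC)O[C@@H](c1ccc(OCOC)cc1)[C@@H]3c1cc(OCOC)cc(OCOC)c1 | intermediate
26 | lithium [(2R,3R)-3-[3,5-bis(methoxymethoxy)phenyl]-6-(methoxymethoxy)-2-[4-(methoxymethoxy)phenyl]-2,3-dihydro-1-benzofuran-5-yl]tri(propan-2-yloxy)borate | [Li+].CC(C)O[B-](OC(C)C)(OC(C)C)c1cc3c(cc1OCOC)O[C@@H](c1ccc(OCOC)cc1)[C@@H]3c1cc(OCOC)cc(OCOC)c1 | intermediate
27 | [(2R,3R)-3-[3,5-bis(methoxymethoxy)phenyl]-6-(methoxymethoxy)-2-[4-(methoxymethoxy)phenyl]-2,3-dihydro-1-benzofuran-5-yl]boronic acid | OB(O)c1cc3c(cc1OCOC)O[C@@H](c1ccc(OCOC)cc1)[C@@H]3c1cc(OCOC)cc(OCOC)c1 | intermediate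
28 | (2S)-2-[(2R,3R)-3-[3,5-bis(methoxymethoxy)phenyl]-6-(methoxymethoxy)-2-[4-(methoxymethoxy)phenyl]-2,3-dihydro-1-benzofuran-5-yl]-8-[(2E)-4-{[tert-butyl(dimethyl)silyl]oxy}-3-methylbut-2-en-1-yl]-5,7-bis(methoxymethoxy)-2,3-dihydro-4H-chromen-4-one | C/C(=C\Cc1c(OCOC)cc(OCOC)c2c1O[C@H](c1cc3c(cc1OCOC)O[C@@H](c1ccc(OCOC)cc1)[C@@H]3c1cc(OCOC)cc(OCOC)c1)CC2=O)CO[Si](C)(C)C(C)(C)C | intermediate
29 | (2S)-2-[(2R,3R)-3-(3,5-dihydroxyphenyl)-6-hydroxy-2-(4-hydroxyphenyl)-2,3-dihydro-1-benzofuran-5-yl]-5,7-dihydroxy-8-[(2E)-4-hydroxy-3-methylbut-2-en-1-yl]-2,3-dihydro-4H-chromen-4-one (CNP0235407.2) | C/C(=C\Cc1c(O)cc(O)c2c1O[C@H](c1cc3c(cc1O)O[C@@H](c1ccc(O)cc1)[C@@H]3c1cc(O)cc(O)c1)CC2=O)CO | target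

**Totals**

Total step count: 18.
Longest linear sequence: 7 steps (for example steps 7, 8, 9, 10, 16, 17, 18).

**Steps most likely to fail**

Step 10 (labelled). What may go wrong: loss of facial discrimination when the benzylide attacks the methide, giving low enantiomeric purity, or benzyl transfer from the electron-rich sulfonium to phenoxide or sulfinate outrunning the annulation. The fallback uses known chemistry, the asymmetric intramolecular C–H insertion of a donor/donor rhodium carbene, and sets out from carbinol 6 and bromide 10. The phenol of 6 is benzylated with 10 (K2CO3, acetone) to give rac-{5-bromo-4-(methoxymethoxy)-2-{[4-(methoxymethoxy)benzyl]oxy}phenyl}[3,5-bis(methoxymethoxy)phenyl]methanol F1, which MnO2 oxidises to the corresponding benzophenone F2. Hydrazine (EtOH, heat) converts this into the hydrazone F3, and MnO2 dehydrogenates F3 to the diaryldiazomethane F4. Rh2(R-PTAD)4, or its antipode if that is the one giving 3R, inserts the carbene into the benzylic C–H bond of the ether to give the cis-(2S,3R)-dihydrobenzofuran F5. Brief treatment with a catalytic anhydrous acid then equilibrates C2 through reversible benzylic C–O ionisation, assisted by the para-oxygenated aryl group, to the more stable trans isomer; any MOM group lost is restored with MOMCl and i-Pr2NEt. The fallback returns to the route at 18.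

Step 17. What may go wrong: slow insertion of the hindered, electron-rich chromone, so that protodeboronation consumes the aryl donor, or incomplete catalyst control at C2. The fallback is the classical chalcone route and sets out from 18 and 24. Bromine–lithium exchange on 18 and quenching with DMF gives (2R,3R)-3-[3,5-bis(methoxymethoxy)phenyl]-6-(methoxymethoxy)-2-[4-(methoxymethoxy)phenyl]-2,3-dihydro-1-benzofuran-5-carbaldehyde F6. Aqueous NaOH in EtOH opens chromone 24, with loss of formate, to 1-{3-[(2E)-4-{[tert-butyl(dimethyl)silyl]oxy}-3-methylbut-2-en-1-yl]-2-hydroxy-4,6-bis(methoxymethoxy)phenyl}ethan-1-one F7. Claisen–Schmidt condensation of F6 with F7 (KOH, EtOH) gives the (E)-2'-hydroxychalcone F8, which cyclises by oxa-Michael addition (NaOAc, EtOH, reflux) to 28 and its (2R)-epimer F9. These two are diastereomers, to be separated by chromatography, and F9 is recycled through F8 under the same conditions. The fallback returns to the route at 28.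

Step 18. What may go wrong: incomplete cleavage of seven acetals under acid mild enough to avoid ionisation of the flavanone C2–O bond (epimerisation at C2) and addition of the 7-hydroxyl to the side-chain alkene. The fallback is a non-protic silyl-transfer deprotection and sets out from 28. TMSOTf and 2,2'-bipyridyl in CH2Cl2 at 0 °C exchange the aryl MOM ethers for trimethylsilyl ethers to give the heptakis(trimethylsilyl) ether F10. Buffered fluoride (HF·pyridine with excess pyridine, THF, 0 °C) then removes all silyl groups, including the tert-butyldimethylsilyl ether. The fallback returns to the route at 29.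

**Further compounds**

F1 | step 10 | rac-{5-bromo-4-(methoxymethoxy)-2-{[4-(methoxymethoxy)benzyl]oxy}phenyl}[3,5-bis(methoxymethoxy)phenyl]methanol | OC(c1cc(OCOC)cc(OCOC)c1)c1cc(Br)c(OCOC)cc1OCc1ccc(OCOC)cc1
F2 | step 10 | {5-bromo-4-(methoxymethoxy)-2-{[4-(methoxymethoxy)benzyl]oxy}phenyl}[3,5-bis(methoxymethoxy)phenyl]methanone | O=C(c1cc(OCOC)cc(OCOC)c1)c1cc(Br)c(OCOC)cc1OCc1ccc(OCOC)cc1
F3 | step 10 | hydrazone of F2 | NN=C(c1cc(OCOC)cc(OCOC)c1)c1cc(Br)c(OCOC)cc1OCc1ccc(OCOC)cc1
F4 | step 10 | {5-bromo-4-(methoxymethoxy)-2-{[4-(methoxymethoxy)benzyl]oxy}phenyl}[3,5-bis(methoxymethoxy)phenyl]diazomethane | [N-]=[N+]=C(c1cc(OCOC)cc(OCOC)c1)c1cc(Br)c(OCOC)cc1OCc1ccc(OCOC)cc1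
F5 | step 10 | (2S,3R)-5-bromo-3-[3,5-bis(methoxymethoxy)phenyl]-6-(methoxymethoxy)-2-[4-(methoxymethoxy)phenyl]-2,3-dihydro-1-benzofuran (cis) | Brc1cc3c(cc1OCOC)O[C@H](c1ccc(OCOC)cc1)[C@@H]3c1cc(OCOC)cc(OCOC)c1
F6 | step 17 | (2R,3R)-3-[3,5-bis(methoxymethoxy)phenyl]-6-(methoxymethoxy)-2-[4-(methoxymethoxy)phenyl]-2,3-dihydro-1-benzofuran-5-carbaldehyde | O=Cc1cc3c(cc1OCOC)O[C@@H](c1ccc(OCOC)cc1)[C@@H]3c1cc(OCOC)cc(OCOC)c1
F7 | step 17 | 1-{3-[(2E)-4-{[tert-butyl(dimethyl)silyl]oxy}-3-methylbut-2-en-1-yl]-2-hydroxy-4,6-bis(methoxymethoxy)phenyl}ethan-1-one | CC(=O)c1c(O)c(C/C=C(\C)CO[Si](C)(C)C(C)(C)C)c(OCOC)cc1OCOC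
F8 | step 17 | (2E)-1-{3-[(2E)-4-{[tert-butyl(dimethyl)silyl]oxy}-3-methylbut-2-en-1-yl]-2-hydroxy-4,6-bis(methoxymethoxy)phenyl}-3-[(2R,3R)-3-[3,5-bis(methoxymethoxy)phenyl]-6-(methoxymethoxy)-2-[4-(methoxymethoxy)phenyl]-2,3-dihydro-1-benzofuran-5-yl]prop-2-en-1-one | O=C(/C=C/c1cc3c(cc1OCOC)O[C@@H](c1ccc(OCOC)cc1)[C@@H]3c1cc(OCOC)cc(OCOC)c1)c1c(O)c(C/C=C(\C)CO[Si](C)(C)C(C)(C)C)c(OCOC)cc1OCOC
F9 | step 17 | (2R)-epimer of 28 at the flavanone carbon | C/C(=C\Cc1c(OCOC)cc(OCOC)c2c1O[C@@H](c1cc3c(cc1OCOC)O[C@@H](c1ccc(OCOC)cc1)[C@@H]3c1cc(OCOC)cc(OCOC)c1)CC2=O)CO[Si](C)(C)C(C)(C)C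
F10 | step 18 | heptakis(trimethylsilyl) ether corresponding to 28 (all seven MOM groups exchanged for trimethylsilyl, tert-butyldimethylsilyl ether retained) | C/C(=C\Cc1c(O[Si](C)(C)C)cc(O[Si](C)(C)C)c2c1O[C@H](c1cc3c(cc1O[Si](C)(C)C)O[C@@H](c1ccc(O[Si](C)(C)C)cc1)[C@@H]3c1cc(O[Si](C)(C)C)cc(O[Si](C)(C)C)c1)CC2=O)CO[Si](C)(C)C(C)(C)C
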